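**Retrosynthetic overview**
1. Jaspaquinol ⇐ its bis-MOM ether (mild acid) ⇐ an allylic phenyl sulfone (Pd-catalysed hydride desulfonylation).
2. The ring-CH2–CH2 bond is made by alkylating the β-cyclogeranyl phenyl sulfone anion with an (E,E)-8-bromogeranyl arene (C10 + C16 sulfone coupling).
3. The bromide comes from SeO2 allylic oxidation of 2-geranylhydroquinone bis-MOM ether, itself from ortho-lithiation/Cu allylation of hydroquinone bis-MOM ether with geranyl bromide.
4. No ring is constructed: the cyclohexene is bought as β-cyclocitral and the arene as hydroquinone. The 2E alkene is bought in geranyl bromide and the 6E alkene is set by the SeO2 step.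

Assumption: the target has no stereogenic centre (it is achiral), so "single enantiomer" reduces to controlling the two E trisubstituted alkenes. This route is designed from known reaction classes and has not been run.

**Route**

Step 1
Reactants: 1, β-cyclocitral (2,6,6-trimethylcyclohex-1-ene-1-carbaldehyde)
Product: 2, β-cyclogeraniol [(2,6,6-trimethylcyclohex-1-en-1-yl)methanol]
Conditions: NaBH4, MeOH, 0 °C → rt
Reagents that add atoms: none
Why: Simple 1,2-hydride reduction of a hindered enal; no stereocentre is formed.

Step 2
Reactants: 2, β-cyclogeraniol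
Product: 3, β-cyclogeranyl bromide [2-(bromomethyl)-1,3,3-trimethylcyclohex-1-ene], used crude
Conditions: PBr3, pyridine (cat.), Et2O, 0 °C
Reagents that add atoms: phosphorus tribromide, BrP(Br)Br
Why: Allylic alcohol to bromide via the phosphite ester; the primary bromide with the tetrasubstituted alkene is the thermodynamically preferred allylic isomer.

Step 3
Reactants: 3, β-cyclogeranyl bromide; 4, sodium benzenesulfinate
Product: 5, β-cyclogeranyl phenyl sulfone {[(2,6,6-trimethylcyclohex-1-en-1-yl)methyl]sulfonyl}benzene
Conditions: PhSO2Na, DMF, rt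
Reagents that add atoms: sodium benzenesulfinate (4), [Na+].[O-]S(=O)c1ccccc1
Why: SN2 S-alkylation of the sulfinate by a reactive primary allylic bromide gives the crystalline sulfone.

Step 4
Reactants: 6, hydroquinone; 7, chloromethyl methyl ether (MOMCl)
Product: 8, 1,4-bis(methoxymethoxy)benzene
Conditions: NaH, MOMCl, DMF, 0 °C → rt
Reagents that add atoms: MOMCl (7), COCCl
Why: Williamson-type O-alkylation of both phenoxides; MOM is both the protecting group and the directing group for the next step.

Step 5
Reactants: 8, 1,4-bis(methoxymethoxy)benzene; 9, geranyl bromide [(2E)-1-bromo-3,7-dimethylocta-2,6-diene]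
Product: 10, 2-[(2E)-3,7-dimethylocta-2,6-dien-1-yl]-1,4-bis(methoxymethoxy)benzene
Conditions: n-BuLi, TMEDA, THF, 0 °C; CuBr·SMe2, −78 °C; then 9, −78 °C → rt
Reagents that add atoms: geranyl bromide (9), CC(C)=CCC/C(C)=C/CBr
Why: Directed ortho-metalation (all four ring positions are equivalent) followed by Cu-mediated SN2 allylation at the primary carbon, which keeps the 2E alkene.

Step 6
Reactants: 10, geranyl arene
Product: 11, (2E,6E)-8-[2,5-bis(methoxymethoxy)phenyl]-2,6-dimethylocta-2,6-dien-1-ol
Conditions: SeO2 (cat.), t-BuOOH, salicylic acid (cat.), CH2Cl2, 0 °C → rt; then NaBH4, MeOH, 0 °C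
Reagents that add atoms: selenium dioxide, O=[Se]=O (oxygen donor, re-oxidised by tert-butyl hydroperoxide, CC(C)(C)OO)
Why: Sharpless-type SeO2 allylic oxidation (ene reaction then [2,3]-shift) attacks the terminal gem-dimethyl alkene at its E-methyl, which sets the second E alkene; the NaBH4 work-up returns any over-oxidised enal to the alcohol.

Step 7
Reactants: 11, allylic alcohol
Product: 12, 2-[(2E,6E)-8-bromo-3,7-dimethylocta-2,6-dien-1-yl]-1,4-bis(methoxymethoxy)benzene
Conditions: MsCl, Et3N, THF, −40 °C; then LiBr, THF, 0 °C
Reagents that add atoms: lithium bromide, [Li+].[Br-]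
Why: Mesylation then SN2 bromide displacement under non-acidic conditions keeps the MOM ethers and the alkene geometry.

Step 8
Reactants: 5, β-cyclogeranyl phenyl sulfone; 12, allylic bromide
Product: 13, {[(3E,7E)-9-[2,5-bis(methoxymethoxy)phenyl]-3,7-dimethyl-1-(2,6,6-trimethylcyclohex-1-en-1-yl)nona-3,7-dien-1-yl]sulfonyl}benzene (racemic at the sulfonyl carbon)
Conditions: 5, n-BuLi, THF/HMPA, −78 °C; then 12, −78 → −20 °C
Reagents that add atoms: none (both partners are the numbered reactants)
Why: Julia/Biellmann-type α-alkylation of the allylic sulfone carbanion with an unhindered primary allylic bromide (SN2, γ-attack blocked by the fully substituted ring carbon); the new stereocentre is racemic and is removed in step 9.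

Step 9
Reactants: 13, coupled sulfone
Product: 14, 2-[(2E,6E)-3,7-dimethyl-9-(2,6,6-trimethylcyclohex-1-en-1-yl)nona-2,6-dien-1-yl]-1,4-bis(methoxymethoxy)benzene
Conditions: PdCl2(dppp) (10 mol %), LiEt3BH, THF, 0 °C → rt
Reagents that add atoms: none
Why: Pd-catalysed reductive desulfonylation via a π-allyl intermediate, with hydride delivered to the less substituted terminus so the tetrasubstituted ring alkene stays in place; the chain alkenes and MOM ethers are untouched.

Step 10
Reactants: 14, bis-MOM jaspaquinol
Product: 15, jaspaquinol, 2-[(2E,6E)-3,7-dimethyl-9-(2,6,6-trimethylcyclohex-1-en-1-yl)nona-2,6-dien-1-yl]benzene-1,4-diol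
Conditions: HCl (cat.), MeOH, rt, degassed under Ar; aqueous Na2S2O4 wash on work-up
Reagents that add atoms: none
Why: Mild acetal methanolysis removes both MOM groups below the acidity needed for chroman formation or polyene cyclisation; exclusion of air and a dithionite wash keep the hydroquinone reduced.

**Compound list**
1 | β-cyclocitral | CC1=C(C=O)C(C)(C)CCC1 | starting material
2 | β-cyclogeraniol | CC1=C(CO)C(C)(C)CCC1 | intermediate
3 | β-cyclogeranyl bromide | CC1=C(CBr)C(C)(C)CCC1 | intermediate
4 | sodium benzenesulfinate | [Na+].[O-]S(=O)c1ccccc1 | starting material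
5 | β-cyclogeranyl phenyl sulfone | CC1=C(CS(=O)(=O)c2ccccc2)C(C)(C)CCC1 | intermediate
6 | hydroquinone | Oc1ccc(O)cc1 | starting material
7 | chloromethyl methyl ether (MOMCl) | COCCl | starting material
8 | 1,4-bis(methoxymethoxy)benzene | COCOc1ccc(OCOC)cc1 | intermediate
9 | geranyl bromide, (2E) | CC(C)=CCC/C(C)=C/CBr | starting material
10 | 2-[(2E)-geranyl]-1,4-bis(methoxymethoxy)benzene | CC(C)=CCC/C(C)=C/Cc1cc(OCOC)ccc1OCOC | intermediate
11 | (2E,6E)-8-[2,5-bis(methoxymethoxy)phenyl]-2,6-dimethylocta-2,6-dien-1-ol | OC/C(C)=C/CC/C(C)=C/Cc1cc(OCOC)ccc1OCOC | intermediate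
12 | 2-[(2E,6E)-8-bromo-3,7-dimethylocta-2,6-dien-1-yl]-1,4-bis(methoxymethoxy)benzene | BrC/C(C)=C/CC/C(C)=C/Cc1cc(OCOC)ccc1OCOC | intermediate
13 | coupled allylic phenyl sulfone (racemic at C–SO2Ph; 3E,7E) | CC1=C(C(C/C(C)=C/CC/C(C)=C/Cc2cc(OCOC)ccc2OCOC)S(=O)(=O)c2ccccc2)C(C)(C)CCC1 | intermediate
14 | jaspaquinol bis-MOM ether (2E,6E) | CC1=C(CC/C(C)=C/CC/C(C)=C/Cc2cc(OCOC)ccc2OCOC)C(C)(C)CCC1 | intermediate
15 | jaspaquinol | CC1=C(CC/C(C)=C/CC/C(C)=C/Cc2cc(O)ccc2O)C(C)(C)CCC1 | target

**Step count**
Total: 10 steps. Longest linear sequence: 7 steps (hydroquinone 6 → 15, steps 4–10); the sulfone branch is 3 steps (steps 1–3).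

**Three steps most likely to fail, with fallbacks**
1. Step 6 (SeO2 oxidation of 10): competing oxidation at the internal benzylic/allylic positions and over-oxidation may give a low yield. Fallback: reorder the route. Oxidise geranyl acetate with SeO2/t-BuOOH instead, convert to the 8-bromide, couple with sulfone 5, and desulfonylate/deacetylate to the C20 allylic alcohol. Then brominate and attach lithiated 8 (Cu-mediated) as the last C–C bond.
2. Step 9 (Pd/LiEt3BH desulfonylation): ionisation next to the hindered tetrasubstituted alkene may be slow, or the alkene may migrate to the exocyclic position. Fallback: drop the sulfone union. Oxidise 11 to the enal (MnO2), methylenate (Ph3P=CH2) to the terminal diene, hydroborate the vinyl group with 9-BBN, and run a B-alkyl Suzuki coupling with 2,6,6-trimethylcyclohex-1-enyl triflate (from 2,2,6-trimethylcyclohexanone).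
3. Step 10 (acidic MOM removal): chroman formation by phenol addition to the 2,3-alkene, or air oxidation to the quinone. Fallback: carry the arene as the dimethyl ether (start from commercial 1,4-dimethoxybenzene, which removes step 4). Unmask without acid by CAN oxidation to the quinone, then reduce with Na2S2O4 to the hydroquinone.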